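**Plan**
1. Cuts: (a) the lactam N–CH2 bond and, drawn backwards, a bond across the nine-membered ring from the lactam carbonyl carbon to the ketone α-carbon (which is also the lactone β-carbon), giving a 2-acylcyclopentanone; (b) the CH2–CH(N) bond β to the ketone (Mannich); (c) the two C–C bonds joining the fused-lactone carbonyl to its α-carbon and the lactone C–O carbon to the β-carbon (one [2+2], then Baeyer–Villiger); (d) the CH(Et)–CH(chlorobutyl) bond (Ireland–Claisen).
2. Enabling feature: in the nine-membered ring the lactam carbonyl carbon and the lactone β-carbon are 1,5-related through the chain-bearing, ethyl-bearing and C–O carbons. Tying them gives a cyclopentane in which the future C–O carbon (as a keteniminium carbon) sits three atoms from a 1,1-disubstituted alkene carrying the future β- and α-carbons.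
3. Forward order: acyclic amide → cyclopentane and cyclobutanone together → fused γ-lactone → methyl and acetyl groups → Mannich union with the pendant lactone → six-membered ketimine → seven-membered ring (N-alkylation) → nine-membered ring (C–C fragmentation).
4. Stereochemistry: ethyl/chain pair by chirality transfer from (S)-but-3-en-2-ol; ring-fusion C–O carbon from the cycloaddition (anti to that pair); lactone methyl by convex-face alkylation; pendant lactone from (R)-glyceraldehyde acetonide and a cis-hydrogenation; N-bearing carbon from the (R)-sulfinyl auxiliary; ketone α-carbon by final equilibration.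

Key step: step 9

Assumption: the CH between the ring ketone and the fused lactone is the only readily enolisable stereocenter of the target, and its configuration in the target is taken to be the thermodynamically preferred one.

Step 1
Reactants: 1 6-chlorohex-1-ene; 2 (S)-but-3-en-2-ol
Product: 3 (2S,3E)-8-chlorooct-3-en-2-ol
Conditions: second-generation Grubbs catalyst (cat.), CH2Cl2, 40 °C
Reagents that add atoms: none
Why: Olefin cross-metathesis of a terminal alkene with a secondary allylic alcohol should give the E-disubstituted allylic alcohol, and the carbinol center of 2 is not touched.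

Step 2
Reactants: 3 (2S,3E)-8-chlorooct-3-en-2-ol; 4 butanoyl chloride
Product: 5 (2S,3E)-8-chlorooct-3-en-2-yl butanoate
Conditions: Et3N, DMAP (cat.), CH2Cl2, 0 °C
Reagents that add atoms: none
Why: DMAP-catalysed acylation of a secondary alcohol with an acid chloride, with no stereocenter affected.

Step 3
Reactants: 5 (2S,3E)-8-chlorooct-3-en-2-yl butanoate
Product: 8 (2R,3R,4E)-3-(4-chlorobutyl)-2-ethylhex-4-enoic acid, via silyl ketene acetal 6 (not isolated), via trimethylsilyl ester 7 (not isolated)
Conditions: LiN(iPr)2, THF, −78 °C; Me3SiCl, Et3N; −78 → 60 °C; then 1 M HCl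
Reagents that add atoms: none
Why: Ireland–Claisen rearrangement, in which kinetic enolisation in THF places the ethyl group trans to OSiMe3 and the chair transition state with the carbinol methyl equatorial should transfer the (S)-carbinol chirality to the anti (2R,3R) pair and the E-alkene.

Step 4
Reactants: 8 (2R,3R,4E)-3-(4-chlorobutyl)-2-ethylhex-4-enoic acid
Product: 10 (3R,4R,5E)-4-(4-chlorobutyl)-1-diazo-3-ethylhept-5-en-2-one, via mixed carbonic anhydride 9 (not isolated)
Conditions: i-BuOCOCl, N-methylmorpholine, THF, −15 °C; then CH2N2, Et2O, 0 °C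
Reagents that add atoms: diazomethane, C=[N+]=[N-]
Why: First stage of the Arndt–Eistert homologation, acylation of diazomethane by a mixed anhydride, which should leave the α-stereocenter intact.

Step 5
Reactants: 10 (3R,4R,5E)-4-(4-chlorobutyl)-1-diazo-3-ethylhept-5-en-2-one
Product: 12 (3S,4S,5E)-4-(4-chlorobutyl)-3-ethyl-1-(pyrrolidin-1-yl)hept-5-en-1-one, via ketene 11 (not isolated)
Conditions: PhCO2Ag (cat.), pyrrolidine, THF, 25 °C, dark
Reagents that add atoms: pyrrolidine, C1CCNC1
Why: Silver-catalysed Wolff rearrangement with retention at the migrating carbon, the ketene being trapped by pyrrolidine to give the one-carbon-homologated amide needed for iminium activation.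

Step 6
Reactants: 12 (3S,4S,5E)-4-(4-chlorobutyl)-3-ethyl-1-(pyrrolidin-1-yl)hept-5-en-1-one
Product: 14 (2S,3S)-2-(4-chlorobutyl)-3-ethyl-5-oxo-5-(pyrrolidin-1-yl)pentanal, via ozonide 13 (not isolated)
Conditions: O3, CH2Cl2, −78 °C; then Me2S, −78 → 25 °C
Reagents that add atoms: ozone, [O-][O+]=O
Why: Ozonolysis with reductive work-up should cleave the only alkene to the α-branched aldehyde, the amide and the alkyl chloride being inert.

Step 7
Reactants: 14 (2S,3S)-2-(4-chlorobutyl)-3-ethyl-5-oxo-5-(pyrrolidin-1-yl)pentanal; 15 2-chlorobuta-1,3-diene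
Product: 17 (3S,4S,5R)-4-(4-chlorobutyl)-3-ethyl-5-hydroxy-6-methylidene-1-(pyrrolidin-1-yl)oct-7-en-1-one, via dienyl Grignard reagent 16 (not isolated)
Conditions: 15, Mg, THF, 60 °C; then 14, THF, −78 °C; H2O
Reagents that add atoms: none
Why: Grignard addition to the aldehyde, in which Felkin–Anh approach anti to the branched C-3 substituent should favour the (5R) carbinol; this center is later oxidised, so its configuration matters only for the selectivity of steps 9 and 11.

Step 8
Reactants: 17 (3S,4S,5R)-4-(4-chlorobutyl)-3-ethyl-5-hydroxy-6-methylidene-1-(pyrrolidin-1-yl)oct-7-en-1-one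
Product: 18 (3S,4S,5R)-5-(tert-butyldimethylsilyloxy)-4-(4-chlorobutyl)-3-ethyl-6-methylidene-1-(pyrrolidin-1-yl)oct-7-en-1-one
Conditions: t-BuMe2SiOTf, 2,6-lutidine, CH2Cl2, −78 → 0 °C
Reagents that add atoms: tert-butyldimethylsilyl triflate, CC(C)(C)[Si](C)(C)OS(=O)(=O)C(F)(F)F
Why: Silyl triflate silylation of a hindered secondary alcohol, which masks the hydroxyl against triflic anhydride.

Step 9
Reactants: 18 (3S,4S,5R)-5-(tert-butyldimethylsilyloxy)-4-(4-chlorobutyl)-3-ethyl-6-methylidene-1-(pyrrolidin-1-yl)oct-7-en-1-one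
Product: 22 (1R,2R,3S,4R,5S)-2-(tert-butyldimethylsilyloxy)-3-(4-chlorobutyl)-1-ethenyl-4-ethylbicyclo[3.2.0]heptan-6-one, via O-triflyl iminium triflate 19 (not isolated), via keteniminium triflate 20 (not isolated), via cyclobutaniminium triflate 21 (not isolated)
Conditions: Tf2O, 2,4,6-collidine, ClCH2CH2Cl, 0 → 80 °C; then H2O, 80 °C
Reagents that add atoms: water, O
Why: Amide activation with Tf2O and collidine gives an aldo-keteniminium ion that should undergo an intramolecular keteniminium–olefin [2+2] cycloaddition, the closest known reaction type being the cyclisation of tethered keteniminium salts to bicyclo[3.2.0]heptan-6-ones. The iminium carbon bonds first to the terminal CH2 of the substituted diene double bond, which puts the developing charge on a tertiary allylic carbon, and the α-carbon then closes onto that carbon, so the cyclopentane forms by 5-exo closure and the cyclobutane by collapse of the same zwitterion in one asynchronous event. The three-atom tether allows only cis fusion, which fixes the two new ring-fusion centers relative to each other. Their sense relative to the chain is set by the ethyl and chlorobutyl groups, which should stay on the convex face, anti to the forming four-membered ring. The step needs regioselectivity for the substituted double bond and [2+2] over [4+2] periselectivity; the tertiary allyl cation stabilisation and a tether too short to span the diene termini secure both. Hydrolysis of the cyclobutaniminium salt then gives the ketone.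

Step 10
Reactants: 22 (1R,2R,3S,4R,5S)-2-(tert-butyldimethylsilyloxy)-3-(4-chlorobutyl)-1-ethenyl-4-ethylbicyclo[3.2.0]heptan-6-one
Product: 23 (3aR,4R,5S,6R,6aS)-4-(tert-butyldimethylsilyloxy)-5-(4-chlorobutyl)-3a-ethenyl-6-ethylhexahydro-2H-cyclopenta[b]furan-2-one
Conditions: m-CPBA, NaHCO3, CH2Cl2, 0 °C
Reagents that add atoms: 3-chloroperbenzoic acid, OOC(=O)c1cccc(Cl)c1
Why: Baeyer–Villiger oxidation of the strained cyclobutanone, in which the ring-fusion CH should migrate with retention in preference to the CH2 and the terminal vinyl group should react far more slowly.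

Step 11
Reactants: 23 (3aR,4R,5S,6R,6aS)-4-(tert-butyldimethylsilyloxy)-5-(4-chlorobutyl)-3a-ethenyl-6-ethylhexahydro-2H-cyclopenta[b]furan-2-one
Product: 25 (3S,3aS,4R,5S,6R,6aS)-4-(tert-butyldimethylsilyloxy)-5-(4-chlorobutyl)-3a-ethenyl-6-ethyl-3-methylhexahydro-2H-cyclopenta[b]furan-2-one, via lithium enolate 24 (not isolated)
Conditions: LiN(iPr)2, THF, −78 °C; then MeI, −78 → −40 °C
Reagents that add atoms: iodomethane, CI
Why: Lactone enolate alkylation, in which iodomethane should enter from the convex face of the cis-fused bicycle, anti to the cyclopentane ring and its endo silyloxy group and cis to the small angular vinyl group.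

Step 12
Reactants: 25 (3S,3aS,4R,5S,6R,6aS)-4-(tert-butyldimethylsilyloxy)-5-(4-chlorobutyl)-3a-ethenyl-6-ethyl-3-methylhexahydro-2H-cyclopenta[b]furan-2-one
Product: 26 (3S,3aR,4R,5S,6R,6aS)-3a-acetyl-4-(tert-butyldimethylsilyloxy)-5-(4-chlorobutyl)-6-ethyl-3-methylhexahydro-2H-cyclopenta[b]furan-2-one
Conditions: PdCl2 (cat.), CuCl, O2 (1 atm), DMF/H2O, 25 °C
Reagents that add atoms: dioxygen, O=O
Why: Tsuji–Wacker oxidation of the terminal vinyl group should give the methyl ketone by Markovnikov hydroxypalladation (oxygen delivered through water, which is re-formed on reoxidation), with no stereocenter touched.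

Step 13
Reactants: 27 (R)-2,2-dimethyl-1,3-dioxolane-4-carbaldehyde; 28 ethyl 2-[bis(2,2,2-trifluoroethoxy)phosphoryl]propanoate
Product: 29 ethyl (2Z)-3-[(4S)-2,2-dimethyl-1,3-dioxolan-4-yl]-2-methylprop-2-enoate
Conditions: KN(SiMe3)2, 18-crown-6, THF, −78 °C
Reagents that add atoms: none
Why: Still–Gennari olefination should give the Z-trisubstituted enoate required for lactonisation, the dioxolane stereocenter being unaffected.

Step 14
Reactants: 29 ethyl (2Z)-3-[(4S)-2,2-dimethyl-1,3-dioxolan-4-yl]-2-methylprop-2-enoate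
Product: 31 (5S)-5-(hydroxymethyl)-3-methylfuran-2(5H)-one, via diol ester 30 (not isolated)
Conditions: 1 M HCl, THF, 25 °C
Reagents that add atoms: none
Why: Acidic acetonide cleavage followed by lactonisation of the Z-γ-hydroxy enoate, which should close the five-membered butenolide on the secondary hydroxyl.

Step 15
Reactants: 31 (5S)-5-(hydroxymethyl)-3-methylfuran-2(5H)-one
Product: 32 (3S,5S)-5-(hydroxymethyl)-3-methyloxolan-2-one
Conditions: H2 (1 atm), Rh/Al2O3, EtOAc, 25 °C
Reagents that add atoms: none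
Why: Heterogeneous hydrogenation should deliver hydrogen to the butenolide face opposite the hydroxymethyl group, giving the cis-2,4-disubstituted lactone.

Step 16
Reactants: 32 (3S,5S)-5-(hydroxymethyl)-3-methyloxolan-2-one
Product: 33 (2S,4S)-4-methyl-5-oxooxolane-2-carbaldehyde
Conditions: Dess–Martin periodinane, NaHCO3, CH2Cl2, 0 → 25 °C
Reagents that add atoms: none
Why: Dess–Martin oxidation of a primary alcohol under buffered conditions that should not epimerise the α-oxygenated center.

Step 17
Reactants: 33 (2S,4S)-4-methyl-5-oxooxolane-2-carbaldehyde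
Product: 34 (R)-N-{(E)-[(2S,4S)-4-methyl-5-oxooxolan-2-yl]methylidene}-2-methylpropane-2-sulfinamide
Conditions: (R)-t-BuS(O)NH2, CuSO4, CH2Cl2, 25 °C
Reagents that add atoms: (R)-2-methylpropane-2-sulfinamide, CC(C)(C)[S@@](=O)N
Why: Dehydrative condensation of an aldehyde with tert-butanesulfinamide should give the E-configured N-sulfinyl imine.

Step 18
Reactants: 26 (3S,3aR,4R,5S,6R,6aS)-3a-acetyl-4-(tert-butyldimethylsilyloxy)-5-(4-chlorobutyl)-6-ethyl-3-methylhexahydro-2H-cyclopenta[b]furan-2-one; 34 (R)-N-{(E)-[(2S,4S)-4-methyl-5-oxooxolan-2-yl]methylidene}-2-methylpropane-2-sulfinamide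
Product: 36 (R)-N-{(1S)-3-[(3S,3aR,4R,5S,6R,6aS)-4-(tert-butyldimethylsilyloxy)-5-(4-chlorobutyl)-6-ethyl-3-methyl-2-oxohexahydro-2H-cyclopenta[b]furan-3a-yl]-1-[(2S,4S)-4-methyl-5-oxooxolan-2-yl]-3-oxopropyl}-2-methylpropane-2-sulfinamide, via lithium enolate 35 (not isolated)
Conditions: LiN(SiMe3)2, THF, −78 °C; then 34, −78 °C; aq. NH4Cl
Reagents that add atoms: none
Why: Mannich-type addition of the methyl ketone enolate (the only enolisable position of the neopentyl ketone) to the N-sulfinyl imine through a lithium-chelated chair transition state, in which the (R)-sulfinyl group should direct attack to give the (S)-amine carbon.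

Step 19
Reactants: 36 (silyl ether Mannich adduct named in step 18)
Product: 37 (R)-N-{(1S)-3-[(3S,3aS,4R,5S,6R,6aS)-5-(4-chlorobutyl)-6-ethyl-4-hydroxy-3-methyl-2-oxohexahydro-2H-cyclopenta[b]furan-3a-yl]-1-[(2S,4S)-4-methyl-5-oxooxolan-2-yl]-3-oxopropyl}-2-methylpropane-2-sulfinamide
Conditions: HF·pyridine, pyridine, THF, 0 → 25 °C
Reagents that add atoms: none
Why: Fluoride cleavage of the silyl ether under buffered, non-basic conditions that should avoid retro-aldol opening of the β-hydroxy ketone.

Step 20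
Reactants: 37 (alcohol named in step 19)
Product: 38 (R)-N-{(1S)-3-[(3S,3aS,5S,6R,6aS)-5-(4-chlorobutyl)-6-ethyl-3-methyl-2,4-dioxohexahydro-2H-cyclopenta[b]furan-3a-yl]-1-[(2S,4S)-4-methyl-5-oxooxolan-2-yl]-3-oxopropyl}-2-methylpropane-2-sulfinamide
Conditions: Dess–Martin periodinane, pyridine, CH2Cl2, 25 °C
Reagents that add atoms: none
Why: Dess–Martin oxidation under neutral conditions should give the non-enolisable 2-acylcyclopentanone (1,3-diketone) without epimerising the adjacent chain-bearing CH.

Step 21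
Reactants: 38 (1,3-diketone sulfinamide named in step 20)
Product: 40 tricyclic ketimine in which the amine nitrogen of 38 (sulfinyl group removed) is doubly bonded to the cyclopentanone carbon in a six-membered ring (all stereocenters as in 38), via ammonium chloride 39 (not isolated)
Conditions: HCl (4 M in dioxane), MeOH, CH2Cl2, 0 °C; then NaHCO3, 4 Å molecular sieves, CH2Cl2, 25 °C
Reagents that add atoms: none
Why: Acidic cleavage of the N-sulfinyl group followed by intramolecular imine condensation of the primary amine with the ring ketone, which should be favoured under mildly acidic, dehydrating conditions.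

Step 22
Reactants: 40 tricyclic ketimine
Product: 45 target, via alkyl iodide 41 (not isolated), via iminium iodide 42 (not isolated), via carbinolamine 43 (not isolated), via enol 44 (not isolated)
Conditions: NaI, MeCN, 70 °C; then aq. NaHCO3, 25 °C; DBU (cat.), CH2Cl2, 25 °C
Reagents that add atoms: water, O
Why: Proposed new method: Finkelstein exchange gives the iodide, the imine nitrogen (lone pair syn to the chain-bearing carbon) is alkylated in a 7-exo-tet closure, water adds to the α-acyl iminium carbon and the carbinolamine alkoxide expels the ketone enolate (retro-Claisen C–C cleavage), so the cyclopentane opens to the nine-membered keto lactam, whose enol is protonated under equilibrating conditions to the assumed thermodynamic epimer next to the ketone; the closest known reaction types are N-alkylation of cyclic imines and the amine-induced transamidative ring enlargement of 2-acylcycloalkanones.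

**Compound list**
1 | 6-chlorohex-1-ene | C=CCCCCCl | starting material
2 | (S)-but-3-en-2-ol | C[C@H](O)C=C | starting material
3 | (2S,3E)-8-chlorooct-3-en-2-ol | C[C@H](O)/C=C/CCCCCl | intermediate
4 | butanoyl chloride | CCCC(=O)Cl | starting material
5 | (2S,3E)-8-chlorooct-3-en-2-yl butanoate | C[C@H](OC(=O)CCC)/C=C/CCCCCl | intermediate
6 | silyl ketene acetal (ethyl trans to OSiMe3) | CC/C=C(/O[Si](C)(C)C)O[C@@H](C)/C=C/CCCCCl | intermediate
7 | trimethylsilyl ester of acid 8 | CC[C@@H](C(=O)O[Si](C)(C)C)[C@H](CCCCCl)/C=C/C | intermediate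
8 | (2R,3R,4E)-3-(4-chlorobutyl)-2-ethylhex-4-enoic acid | CC[C@@H](C(=O)O)[C@H](CCCCCl)/C=C/C | intermediate
9 | mixed carbonic anhydride of 8 with isobutyl carbonate | CC[C@@H](C(=O)OC(=O)OCC(C)C)[C@H](CCCCCl)/C=C/C | intermediate
10 | (3R,4R,5E)-4-(4-chlorobutyl)-1-diazo-3-ethylhept-5-en-2-one | CC[C@@H](C(=O)C=[N+]=[N-])[C@H](CCCCCl)/C=C/C | intermediate
11 | ketene, (3R,4R,5E)-4-(4-chlorobutyl)-3-ethylhepta-1,5-dien-1-one | CC[C@@H](C=C=O)[C@H](CCCCCl)/C=C/C | intermediate
12 | (3S,4S,5E)-4-(4-chlorobutyl)-3-ethyl-1-(pyrrolidin-1-yl)hept-5-en-1-one | CC[C@@H](CC(=O)N1CCCC1)[C@H](CCCCCl)/C=C/C | intermediate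
13 | ozonide (1,2,4-trioxolane) of 12 | CC[C@@H](CC(=O)N1CCCC1)[C@H](CCCCCl)C1OOC(C)O1 | intermediate
14 | (2S,3S)-2-(4-chlorobutyl)-3-ethyl-5-oxo-5-(pyrrolidin-1-yl)pentanal | CC[C@@H](CC(=O)N1CCCC1)[C@H](CCCCCl)C=O | intermediate
15 | 2-chlorobuta-1,3-diene | C=CC(Cl)=C | starting material
16 | dienyl Grignard reagent, buta-1,3-dien-2-ylmagnesium chloride | C=CC(=C)[Mg]Cl | intermediate
17 | (3S,4S,5R)-4-(4-chlorobutyl)-3-ethyl-5-hydroxy-6-methylidene-1-(pyrrolidin-1-yl)oct-7-en-1-one | CC[C@@H](CC(=O)N1CCCC1)[C@H](CCCCCl)[C@@H](O)C(=C)C=C | intermediate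
18 | (3S,4S,5R)-5-(tert-butyldimethylsilyloxy)-4-(4-chlorobutyl)-3-ethyl-6-methylidene-1-(pyrrolidin-1-yl)oct-7-en-1-one | CC[C@@H](CC(=O)N1CCCC1)[C@H](CCCCCl)[C@@H](O[Si](C)(C)C(C)(C)C)C(=C)C=C | intermediate
19 | O-triflyl iminium triflate of 18 | CC[C@@H](CC(OS(=O)(=O)C(F)(F)F)=[N+]1CCCC1)[C@H](CCCCCl)[C@@H](O[Si](C)(C)C(C)(C)C)C(=C)C=C.[O-]S(=O)(=O)C(F)(F)F | intermediate
20 | keteniminium triflate | CC[C@@H](C=C=[N+]1CCCC1)[C@H](CCCCCl)[C@@H](O[Si](C)(C)C(C)(C)C)C(=C)C=C.[O-]S(=O)(=O)C(F)(F)F | intermediate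
21 | cyclobutaniminium triflate | CC[C@H]1[C@@H]2C(=[N+]3CCCC3)C[C@]2(C=C)[C@H](O[Si](C)(C)C(C)(C)C)[C@H]1CCCCCl.[O-]S(=O)(=O)C(F)(F)F | intermediate
22 | (1R,2R,3S,4R,5S)-2-(tert-butyldimethylsilyloxy)-3-(4-chlorobutyl)-1-ethenyl-4-ethylbicyclo[3.2.0]heptan-6-one | CC[C@H]1[C@@H]2C(=O)C[C@]2(C=C)[C@H](O[Si](C)(C)C(C)(C)C)[C@H]1CCCCCl | intermediate
23 | (3aR,4R,5S,6R,6aS)-4-(tert-butyldimethylsilyloxy)-5-(4-chlorobutyl)-3a-ethenyl-6-ethylhexahydro-2H-cyclopenta[b]furan-2-one | CC[C@H]1[C@@H]2OC(=O)C[C@]2(C=C)[C@H](O[Si](C)(C)C(C)(C)C)[C@H]1CCCCCl | intermediate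
24 | lithium enolate of lactone 23 | CC[C@H]1[C@@H]2OC(O[Li])=C[C@]2(C=C)[C@H](O[Si](C)(C)C(C)(C)C)[C@H]1CCCCCl | intermediate
25 | (3S,3aS,4R,5S,6R,6aS)-4-(tert-butyldimethylsilyloxy)-5-(4-chlorobutyl)-3a-ethenyl-6-ethyl-3-methylhexahydro-2H-cyclopenta[b]furan-2-one | CC[C@H]1[C@@H]2OC(=O)[C@@H](C)[C@]2(C=C)[C@H](O[Si](C)(C)C(C)(C)C)[C@H]1CCCCCl | intermediate
26 | (3S,3aR,4R,5S,6R,6aS)-3a-acetyl-4-(tert-butyldimethylsilyloxy)-5-(4-chlorobutyl)-6-ethyl-3-methylhexahydro-2H-cyclopenta[b]furan-2-one | CC[C@H]1[C@@H]2OC(=O)[C@@H](C)[C@]2(C(C)=O)[C@H](O[Si](C)(C)C(C)(C)C)[C@H]1CCCCCl | intermediate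
27 | (R)-2,2-dimethyl-1,3-dioxolane-4-carbaldehyde | CC1(C)OC[C@@H](O1)C=O | starting material
28 | ethyl 2-[bis(2,2,2-trifluoroethoxy)phosphoryl]propanoate | CCOC(=O)C(C)P(=O)(OCC(F)(F)F)OCC(F)(F)F | starting material
29 | ethyl (2Z)-3-[(4S)-2,2-dimethyl-1,3-dioxolan-4-yl]-2-methylprop-2-enoate | CC1(C)OC[C@@H](O1)/C=C(/C)C(=O)OCC | intermediate
30 | diol ester, ethyl (2Z,4S)-4,5-dihydroxy-2-methylpent-2-enoate | OC[C@@H](O)/C=C(/C)C(=O)OCC | intermediate
31 | (5S)-5-(hydroxymethyl)-3-methylfuran-2(5H)-one | CC1=C[C@@H](CO)OC1=O | intermediate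
32 | (3S,5S)-5-(hydroxymethyl)-3-methyloxolan-2-one | C[C@H]1C[C@@H](CO)OC1=O | intermediate
33 | (2S,4S)-4-methyl-5-oxooxolane-2-carbaldehyde | C[C@H]1C[C@@H](C=O)OC1=O | intermediate
34 | (R)-N-{(E)-[(2S,4S)-4-methyl-5-oxooxolan-2-yl]methylidene}-2-methylpropane-2-sulfinamide | C[C@H]1C[C@@H](/C=N/[S@](=O)C(C)(C)C)OC1=O | intermediate
35 | lithium enolate of methyl ketone 26 | CC[C@H]1[C@@H]2OC(=O)[C@@H](C)[C@]2(C(=C)O[Li])[C@H](O[Si](C)(C)C(C)(C)C)[C@H]1CCCCCl | intermediate
36 | silyl ether Mannich adduct (full name in step 18) | CC[C@H]1[C@@H]2OC(=O)[C@@H](C)[C@]2(C(=O)C[C@H](N[S@](=O)C(C)(C)C)[C@@H]2C[C@H](C)C(=O)O2)[C@H](O[Si](C)(C)C(C)(C)C)[C@H]1CCCCCl | intermediate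
37 | alcohol from 36 (full name in step 19) | CC[C@H]1[C@@H]2OC(=O)[C@@H](C)[C@]2(C(=O)C[C@H](N[S@](=O)C(C)(C)C)[C@@H]2C[C@H](C)C(=O)O2)[C@H](O)[C@H]1CCCCCl | intermediate
38 | 1,3-diketone sulfinamide (full name in step 20) | CC[C@H]1[C@@H]2OC(=O)[C@@H](C)[C@]2(C(=O)C[C@H](N[S@](=O)C(C)(C)C)[C@@H]2C[C@H](C)C(=O)O2)C(=O)[C@H]1CCCCCl | intermediate
39 | ammonium chloride of the desulfinylated amine | CC[C@H]1[C@@H]2OC(=O)[C@@H](C)[C@]2(C(=O)C[C@H]([NH3+])[C@@H]2C[C@H](C)C(=O)O2)C(=O)[C@H]1CCCCCl.[Cl-] | intermediate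
40 | tricyclic ketimine (six-membered C=N ring between the amine nitrogen and the former cyclopentanone carbon) | CC[C@H]1[C@@H]2OC(=O)[C@@H](C)[C@@]23C(=O)C[C@@H]([C@@H]4C[C@H](C)C(=O)O4)N=C3[C@H]1CCCCCl | intermediate
41 | alkyl iodide corresponding to 40 | CC[C@H]1[C@@H]2OC(=O)[C@@H](C)[C@@]23C(=O)C[C@@H]([C@@H]4C[C@H](C)C(=O)O4)N=C3[C@H]1CCCCI | intermediate
42 | iminium iodide (seven-membered ring closed on nitrogen) | CC[C@H]1[C@@H]2OC(=O)[C@@H](C)[C@@]23C(=O)C[C@@H]([C@@H]4C[C@H](C)C(=O)O4)[N+]5=C3[C@H]1CCCC5.[I-] | intermediate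
43 | carbinolamine from hydration of 42 | CC[C@H]1[C@@H]2OC(=O)[C@@H](C)[C@@]23C(=O)C[C@@H]([C@@H]4C[C@H](C)C(=O)O4)N5C3(O)[C@H]1CCCC5 | intermediate
44 | enol of the ring-opened nine-membered keto lactam | CC[C@H]1[C@@H]2OC(=O)[C@@H](C)C2=C(O)C[C@@H]([C@@H]2C[C@H](C)C(=O)O2)N2CCCC[C@@H]1C2=O | intermediate
45 | target | CC[C@H]1[C@@H]2OC(=O)[C@@H](C)[C@H]2C(=O)C[C@@H]([C@@H]2C[C@H](C)C(=O)O2)N2CCCC[C@@H]1C2=O | target

**Step count and risks**
Total step count: 22. Longest linear sequence: 17 steps (steps 1–12 and 18–22); the pendant lactone branch is steps 13–17.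

Steps most likely to fail:

1. Step 22 (proposed new method). The cascade can leave its intended path in two ways. The C–C cleavage may run ahead of N-alkylation (already in step 21, once the free amine meets the diketone), which leaves a secondary lactam that is no longer nucleophilic under neutral conditions. Or the iminium ion may lose the α-proton at the chain-bearing carbon and scramble that center. Fallback with known chemistry, setting out from 38: the sulfinyl group is removed with HCl in dioxane and the amine salt is treated with Et3N in MeOH, so that the primary amine adds to the ring ketone and the carbinolamine fragments (amine-induced ring enlargement of a 2-acylcycloalkanone) to the nine-membered secondary keto lactam F1. Halide exchange with NaI in acetone followed by KOt-Bu in THF at 0 °C then closes the seven-membered ring by lactam N-alkylation, and equilibration next to the ketone returns the route at 45.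

2. Step 9. The diene may be captured by the cation in other ways than four-ring closure (closure at the far diene terminus, oligomerisation), or the allylic silyl ether may ionise under Tf2O. Fallback, setting out from 14, replaces the diene by an isolated 1,1-disubstituted alkene that carries the acetyl group as a ketal. Addition of 1-(2-methyl-1,3-dioxolan-2-yl)ethenyllithium F2 (from 2-(1-bromoethenyl)-2-methyl-1,3-dioxolane and t-BuLi) to 14 should give the allylic alcohol F3. Silylation gives the silyl ether F4, keteniminium cycloaddition on the simple alkene gives the cyclobutanone F5, Baeyer–Villiger oxidation gives the lactone F6, and methylation gives the methyl lactone F7. Ketal hydrolysis (aqueous acid, acetone) returns the route at 26, so the Wacker step is not needed.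

3. Step 11. Facial selectivity may be poor or reversed if the angular vinyl group shields the convex face more than the cyclopentane ring shields the concave one. Fallback sets the center by protonation instead of alkylation: the epimeric methyl lactone F8 (or the mixture) is deprotonated with LiN(iPr)2 at −78 °C and the enolate is quenched with 2,6-di-tert-butylphenol. The proton should take the same, more accessible face that iodomethane took, which turns the methyl group to the convex face and returns the route at 25.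

**Further compounds**
F1 | step 22 | nine-membered secondary keto lactam carrying the 4-chlorobutyl chain (stereocenters as in 45) | CC[C@H]1[C@@H]2OC(=O)[C@@H](C)[C@H]2C(=O)C[C@@H]([C@@H]2C[C@H](C)C(=O)O2)NC(=O)[C@H]1CCCCCl
F2 | step 9 | 1-(2-methyl-1,3-dioxolan-2-yl)ethenyllithium | [Li]C(=C)C1(C)OCCO1
F3 | step 9 | (3S,4S,5R)-4-(4-chlorobutyl)-3-ethyl-5-hydroxy-6-(2-methyl-1,3-dioxolan-2-yl)-1-(pyrrolidin-1-yl)hept-6-en-1-one | CC[C@@H](CC(=O)N1CCCC1)[C@H](CCCCCl)[C@@H](O)C(=C)C1(C)OCCO1
F4 | step 9 | tert-butyldimethylsilyl ether of F3 | CC[C@@H](CC(=O)N1CCCC1)[C@H](CCCCCl)[C@@H](O[Si](C)(C)C(C)(C)C)C(=C)C1(C)OCCO1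
F5 | step 9 | analogue of 22 with 1-(2-methyl-1,3-dioxolan-2-yl) in place of 1-ethenyl | CC[C@H]1[C@@H]2C(=O)C[C@]2(C3(C)OCCO3)[C@H](O[Si](C)(C)C(C)(C)C)[C@H]1CCCCCl
F6 | step 9 | analogue of 23 with 3a-(2-methyl-1,3-dioxolan-2-yl) in place of 3a-ethenyl | CC[C@H]1[C@@H]2OC(=O)C[C@]2(C3(C)OCCO3)[C@H](O[Si](C)(C)C(C)(C)C)[C@H]1CCCCCl
F7 | step 9 | ethylene ketal of methyl ketone 26 | CC[C@H]1[C@@H]2OC(=O)[C@@H](C)[C@]2(C3(C)OCCO3)[C@H](O[Si](C)(C)C(C)(C)C)[C@H]1CCCCCl
F8 | step 11 | C-3 epimer of 25 (methyl on the concave face) | CC[C@H]1[C@@H]2OC(=O)[C@H](C)[C@]2(C=C)[C@H](O[Si](C)(C)C(C)(C)C)[C@H]1CCCCCl
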